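**Plan**
- Cuts: first the two O–Si masks on the 7-OH and 3'-OH. Then C4–C4a, which opens ring C to a (Z)-3-aryloxy-2-arylacrylic acid. Then O1–C2, giving a ring A phenol and an enol tosylate. Then C2–C3 and C3–C1' together, back to a ring B aldehyde and a diazoacetate (1,2-aryl shift). Last ring D, whose C5'–CH= and O–CMe2 bonds both come from a propargyl ether Claisen cascade on 3,4-dihydroxybenzaldehyde.
- Enabling feature: C4a of ring A lies ortho to O1, ortho to the 5-OMe and para to the 7-oxygen, so it is a phloroglucinol-type carbon nucleophile. The O1–C2=C3 arm already attached to ring A holds acyl carbon C4 where only the six-membered ring C can close.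
- Forward order: rings A and B are bought. Ring D is built first on ring B, the C2–C3–C4 unit is then grafted onto ring B, ring A is joined through O1, ring C closes last, and desilylation ends the route.
- Stereochemistry: the target has no stereocentre. The only element to control is the Z geometry of the acrylate (O1 cis to C4). A lithium chelate sets it in the enol tosylation and a retentive addition–elimination passes it on.

Key step: step 9

Assumption: rings A and C carry isoflavone numbers, ring B atoms are primed, ring D is the dimethylpyran fused to ring B; tert-butyl diazoacetate and the silylating, sulfonylating and activating reagents are bought.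

**Step 1**
Reactants: 1 3,4-dihydroxybenzaldehyde; 2 3-chloro-3-methylbut-1-yne
Product: 3 3-hydroxy-4-[(2-methylbut-3-yn-2-yl)oxy]benzaldehyde
Conditions: K2CO3 (1.1 equiv), KI (cat.), DMF, 65 °C, Ar
Reagents that add atoms: none
Why: Williamson-type O-alkylation with a tertiary propargylic chloride; the 4-OH is para to the formyl group and clearly the more acidic, so one equivalent of carbonate should generate only its phenoxide and leave the 3-OH free.

**Step 2**
Reactants: 3 3-hydroxy-4-[(2-methylbut-3-yn-2-yl)oxy]benzaldehyde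
Product: 4 4-[(2-methylbut-3-yn-2-yl)oxy]-3-(triisopropylsilyloxy)benzaldehyde
Conditions: TIPSCl, imidazole, DMF, rt
Reagents that add atoms: triisopropylsilyl chloride (TIPSCl), CC(C)[Si](Cl)(C(C)C)C(C)C
Why: Routine imidazole-promoted silylation of a phenol, done before heating so that the free hydroxyl cannot add to the alkyne, and installing a group that tolerates the later anhydride activation.

**Step 3**
Reactants: 4 4-[(2-methylbut-3-yn-2-yl)oxy]-3-(triisopropylsilyloxy)benzaldehyde
Product: 5 2,2-dimethyl-8-(triisopropylsilyloxy)-2H-chromene-6-carbaldehyde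
Conditions: N,N-diethylaniline, 190 °C
Reagents that add atoms: none
Why: Aromatic propargyl Claisen rearrangement, then tautomerisation, 1,5-hydrogen shift and oxa-6π electrocyclisation build ring D; only one carbon ortho to the ether oxygen bears hydrogen, so a single chromene can form.

**Step 4**
Reactants: 5 2,2-dimethyl-8-(triisopropylsilyloxy)-2H-chromene-6-carbaldehyde; 6 tert-butyl diazoacetate
Product: 7 tert-butyl (Z)-2-[2,2-dimethyl-8-(triisopropylsilyloxy)-2H-chromen-6-yl]-3-hydroxyacrylate (hydrogen-bonded enol of the α-formyl ester)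
Conditions: HBF4·OEt2 (10 mol %), CH2Cl2, −78 °C
Reagents that add atoms: none
Why: Protic acid-catalysed addition of a diazoacetate to an aromatic aldehyde followed by 1,2-aryl shift with loss of N2 is a known route to 3-hydroxy-2-arylacrylates; the ring D oxygen para to the migrating carbon should favour aryl over hydride shift (the Roskamp path), and the product rests as the chelated Z enol.

**Step 5**
Reactants: 7 tert-butyl (Z)-2-[2,2-dimethyl-8-(triisopropylsilyloxy)-2H-chromen-6-yl]-3-hydroxyacrylate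
Product: 8 tert-butyl (Z)-2-[2,2-dimethyl-8-(triisopropylsilyloxy)-2H-chromen-6-yl]-3-(tosyloxy)acrylate
Conditions: TsCl, N-methylimidazole, LiOH, CH2Cl2, 0 °C
Reagents that add atoms: p-toluenesulfonyl chloride (TsCl), Cc1ccc(cc1)S(=O)(=O)Cl
Why: Stereoselective enol tosylation; lithium ties the enolate oxygen and the ester carbonyl into a six-membered chelate, and the N-tosylimidazolium salt sulfonylates that oxygen, so the tosyloxy group should end up cis to the ester (Z).

**Step 6**
Reactants: 9 5-methoxyresorcinol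
Product: 10 3-methoxy-5-(triisopropylsilyloxy)phenol
Conditions: TIPSCl (1.0 equiv), imidazole, DMF, 0 °C → rt
Reagents that add atoms: triisopropylsilyl chloride (TIPSCl), CC(C)[Si](Cl)(C(C)C)C(C)C
Why: Statistical monosilylation of a symmetric resorcinol; the two hydroxyls are equivalent, so only the degree of silylation matters, and unreacted diol and bis-ether separate by chromatography and can be recycled.

**Step 7**
Reactants: 8 tert-butyl (Z)-2-[2,2-dimethyl-8-(triisopropylsilyloxy)-2H-chromen-6-yl]-3-(tosyloxy)acrylate; 10 3-methoxy-5-(triisopropylsilyloxy)phenol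
Product: 11 tert-butyl (Z)-2-[2,2-dimethyl-8-(triisopropylsilyloxy)-2H-chromen-6-yl]-3-[3-methoxy-5-(triisopropylsilyloxy)phenoxy]acrylate
Conditions: Cs2CO3, MeCN, 0 °C → rt
Reagents that add atoms: none
Why: Nucleophilic vinylic substitution by addition–elimination (oxa-Michael addition, then loss of tosylate) at the unhindered β-CH of the acrylate forms O1–C2; with so good a leaving group, expulsion should outrun bond rotation in the ester enolate and the Z geometry should be retained.

**Step 8**
Reactants: 11 tert-butyl (Z)-2-[2,2-dimethyl-8-(triisopropylsilyloxy)-2H-chromen-6-yl]-3-[3-methoxy-5-(triisopropylsilyloxy)phenoxy]acrylate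
Product: 13 (Z)-2-[2,2-dimethyl-8-(triisopropylsilyloxy)-2H-chromen-6-yl]-3-[3-methoxy-5-(triisopropylsilyloxy)phenoxy]acrylic acid, via trimethylsilyl ester 12 (not isolated)
Conditions: TMSOTf, 2,6-lutidine, CH2Cl2, 0 °C; then aqueous pH 5 buffer
Reagents that add atoms: trimethylsilyl triflate (TMSOTf), C[Si](C)(C)OS(=O)(=O)C(F)(F)F (its Me3Si group is held only by 12)
Why: Silyl triflate-mediated tert-butyl ester cleavage (carbonyl O-silylation, loss of isobutene to the hindered base) gives a silyl ester that water hydrolyses; these buffered, hydroxide-free conditions should spare the aryl silyl ethers, ring D and the β-aryloxy group that hydroxide could displace.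

**Step 9**
Reactants: 13 (Z)-2-[2,2-dimethyl-8-(triisopropylsilyloxy)-2H-chromen-6-yl]-3-[3-methoxy-5-(triisopropylsilyloxy)phenoxy]acrylic acid
Product: 15 3-[2,2-dimethyl-8-(triisopropylsilyloxy)-2H-chromen-6-yl]-5-methoxy-7-(triisopropylsilyloxy)-4H-chromen-4-one, via mixed trifluoroacetic anhydride 14 (not isolated)
Conditions: TFAA (1.5 equiv), CH2Cl2 (0.02 M), −20 → 0 °C
Reagents that add atoms: trifluoroacetic anhydride (TFAA), O=C(OC(=O)C(F)(F)F)C(F)(F)F (its CF3CO group is held only by 14)
Why: TFAA turns acid 13 into mixed anhydride 14, whose non-fluorinated acyl carbon C4, made strongly electrophilic by the trifluoroacetate leaving group, is attacked by ring A carbon C4a, and proton loss rearomatises ring A to leave the 4-pyranone. The closest known chemistry is the intramolecular Friedel–Crafts acylation of 3-aryloxyacrylic acids to chromones, together with the TFAA-promoted acylation of phloroglucinol ethers by free carboxylic acids. Ring C closes in a 6-exo-trig mode at the anhydride carbonyl, which the Z geometry allows by holding O1 and C4 on the same side of C2=C3; should that geometry have leaked earlier, the push–pull character of the activated acyl unit lowers the C2–C3 rotation barrier and lets the material return to the reactive arrangement. No stereocentre is formed. The selectivity needed is between the two ring A carbons ortho to O1 (the third free carbon, para to O1, is out of reach of the arm): each is activated by the same three oxygens, two ortho and one para, so electronics barely separate them, and the triisopropylsilyl group decides by crowding its own neighbour and by the peri clash it would suffer with the C4 carbonyl, steering closure to the carbon next to the small methoxy group. Anhydride-level activation in dilute solution at or below 0 °C should leave the ring D alkene and both aryl silyl ethers untouched, and a coumarin cannot form because O1 is already bonded to C2.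

**Step 10**
Reactants: 15 3-[2,2-dimethyl-8-(triisopropylsilyloxy)-2H-chromen-6-yl]-5-methoxy-7-(triisopropylsilyloxy)-4H-chromen-4-one
Product: 16 glycyrrhizaisoflavone B, 7-hydroxy-3-(8-hydroxy-2,2-dimethyl-2H-chromen-6-yl)-5-methoxy-4H-chromen-4-one
Conditions: TBAF (2.2 equiv), AcOH (2.2 equiv), THF, 0 °C
Reagents that add atoms: none
Why: Fluoride-driven cleavage of both aryl silyl ethers; acetic acid buffers the phenoxides so that the base-sensitive pyranone ring is not opened, and the methyl ether and ring D are inert.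

**Compound list**
1 | 3,4-dihydroxybenzaldehyde | O=Cc1ccc(O)c(O)c1 | starting material
2 | 3-chloro-3-methylbut-1-yne | C#CC(C)(C)Cl | starting material
3 | 3-hydroxy-4-[(2-methylbut-3-yn-2-yl)oxy]benzaldehyde | O=Cc1ccc(OC(C)(C)C#C)c(O)c1 | intermediate
4 | 4-[(2-methylbut-3-yn-2-yl)oxy]-3-(triisopropylsilyloxy)benzaldehyde | O=Cc1ccc(OC(C)(C)C#C)c(O[Si](C(C)C)(C(C)C)C(C)C)c1 | intermediate
5 | 2,2-dimethyl-8-(triisopropylsilyloxy)-2H-chromene-6-carbaldehyde | O=Cc1cc(O[Si](C(C)C)(C(C)C)C(C)C)c2OC(C)(C)C=Cc2c1 | intermediate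
6 | tert-butyl diazoacetate | CC(C)(C)OC(=O)C=[N+]=[N-] | starting material
7 | tert-butyl (Z)-2-[2,2-dimethyl-8-(triisopropylsilyloxy)-2H-chromen-6-yl]-3-hydroxyacrylate | O/C=C(\C(=O)OC(C)(C)C)c1cc(O[Si](C(C)C)(C(C)C)C(C)C)c2OC(C)(C)C=Cc2c1 | intermediate
8 | tert-butyl (Z)-2-[2,2-dimethyl-8-(triisopropylsilyloxy)-2H-chromen-6-yl]-3-(tosyloxy)acrylate | Cc1ccc(cc1)S(=O)(=O)O/C=C(\C(=O)OC(C)(C)C)c1cc(O[Si](C(C)C)(C(C)C)C(C)C)c2OC(C)(C)C=Cc2c1 | intermediate
9 | 5-methoxyresorcinol | COc1cc(O)cc(O)c1 | starting material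
10 | 3-methoxy-5-(triisopropylsilyloxy)phenol | COc1cc(O)cc(O[Si](C(C)C)(C(C)C)C(C)C)c1 | intermediate
11 | tert-butyl (Z)-2-[2,2-dimethyl-8-(triisopropylsilyloxy)-2H-chromen-6-yl]-3-[3-methoxy-5-(triisopropylsilyloxy)phenoxy]acrylate | COc1cc(O[Si](C(C)C)(C(C)C)C(C)C)cc(O/C=C(\C(=O)OC(C)(C)C)c2cc(O[Si](C(C)C)(C(C)C)C(C)C)c3OC(C)(C)C=Cc3c2)c1 | intermediate
12 | trimethylsilyl (Z)-2-[2,2-dimethyl-8-(triisopropylsilyloxy)-2H-chromen-6-yl]-3-[3-methoxy-5-(triisopropylsilyloxy)phenoxy]acrylate | COc1cc(O[Si](C(C)C)(C(C)C)C(C)C)cc(O/C=C(\C(=O)O[Si](C)(C)C)c2cc(O[Si](C(C)C)(C(C)C)C(C)C)c3OC(C)(C)C=Cc3c2)c1 | intermediate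
13 | (Z)-2-[2,2-dimethyl-8-(triisopropylsilyloxy)-2H-chromen-6-yl]-3-[3-methoxy-5-(triisopropylsilyloxy)phenoxy]acrylic acid | COc1cc(O[Si](C(C)C)(C(C)C)C(C)C)cc(O/C=C(\C(=O)O)c2cc(O[Si](C(C)C)(C(C)C)C(C)C)c3OC(C)(C)C=Cc3c2)c1 | intermediate
14 | (Z)-2-[2,2-dimethyl-8-(triisopropylsilyloxy)-2H-chromen-6-yl]-3-[3-methoxy-5-(triisopropylsilyloxy)phenoxy]acrylic trifluoroacetic anhydride | COc1cc(O[Si](C(C)C)(C(C)C)C(C)C)cc(O/C=C(\C(=O)OC(=O)C(F)(F)F)c2cc(O[Si](C(C)C)(C(C)C)C(C)C)c3OC(C)(C)C=Cc3c2)c1 | intermediate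
15 | 3-[2,2-dimethyl-8-(triisopropylsilyloxy)-2H-chromen-6-yl]-5-methoxy-7-(triisopropylsilyloxy)-4H-chromen-4-one | COc1cc(O[Si](C(C)C)(C(C)C)C(C)C)cc2occ(-c3cc(O[Si](C(C)C)(C(C)C)C(C)C)c4OC(C)(C)C=Cc4c3)c(=O)c12 | intermediate
16 | glycyrrhizaisoflavone B | COc1cc(O)cc2occ(-c3cc(O)c4c(c3)C=CC(C)(C)O4)c(=O)c12 | target

**Step count**
Total step count: 10.
Longest linear sequence: 9 (steps 1–5 and 7–10); step 6 is the one-step ring A branch.

**Steps most likely to fail**

**Step 9.** Acylation at the ring A carbon flanked by O1 and the silyl ether may compete with acylation next to the methoxy group (poor site selectivity).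
- The fallback sets out from 8 and comes back at 15. It removes the choice of site by making ring A symmetric.
- Phloroglucinol is silylated twice (TIPSCl, imidazole, DMF) to 3,5-bis(triisopropylsilyloxy)phenol F1.
- F1 takes the place of 10 in the displacement on 8 (Cs2CO3, MeCN) and should give the tert-butyl (Z)-3-[3,5-bis(triisopropylsilyloxy)phenoxy]acrylate F2.
- TMSOTf/2,6-lutidine leads through the trimethylsilyl ester F3 to the acid F4.
- TFAA leads through the mixed anhydride F5 to the 5,7-bis(silyloxy)isoflavone F6. The two ortho carbons are equivalent here, so only one mode of closure exists.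
- TBAF/AcOH strips all three silyl groups to the 5,7,3'-triol F7.
- TIPSCl (2 equiv)/imidazole should then silylate the 7-OH and the ring B hydroxyl but not the 5-OH, which is locked in a hydrogen bond to the C4 carbonyl. This gives the 5-hydroxy bis-silyl ether F8.
- MeI/Ag2O (CH2Cl2, dark), the usual way to methylate chelated peri-hydroxyls, delivers 15.

**Step 7.** Three things may go wrong. The enolate formed on phenoxide addition may live long enough to rotate, so the Z geometry leaks. Phenoxide may attack sulfur instead of carbon (sulfonyl transfer). Ring A may react through carbon.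
- The fallback sets out from 7 and comes back at 11. It makes the O1–C2 bond at palladium instead of by conjugate addition.
- The lithium enolate of 7 (LiHMDS, THF, −78 °C) is trapped with N-phenyltriflimide to give the (Z)-enol triflate F9.
- Buchwald–Hartwig-type etherification with 10 follows (Pd2(dba)3, 2-(di-tert-butylphosphino)biphenyl, K3PO4, toluene, 60 °C).
- It proceeds by oxidative addition of zerovalent palladium into the C–OTf bond and C–O reductive elimination, both with retention at the alkene, and gives 11.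

**Step 4.** Hydride shift may outrun aryl shift after the diazoacetate has added (β-keto ester formation), or the acid catalyst may erode ring D or the silyl ether.
- The fallback sets out from 5 and comes back at 7. It builds the chain one carbon at a time without acid.
- Pinnick oxidation of 5 (NaClO2, NaH2PO4, 2-methylbut-2-ene, t-BuOH/H2O) gives the chromene-6-carboxylic acid F10.
- Oxalyl chloride with catalytic DMF gives the acid chloride F11.
- Diazomethane/Et3N gives the diazoketone F12.
- The Wolff rearrangement of the Arndt–Eistert sequence (PhCO2Ag, Et3N, t-BuOH) gives the tert-butyl arylacetate F13.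
- Crossed Claisen condensation (LDA, THF, −78 °C; then HCO2Et) with a mildly acidic quench returns enol 7.

**Further compounds**
F1 | step 9 | 3,5-bis(triisopropylsilyloxy)phenol | Oc1cc(O[Si](C(C)C)(C(C)C)C(C)C)cc(O[Si](C(C)C)(C(C)C)C(C)C)c1
F2 | step 9 | tert-butyl (Z)-3-[3,5-bis(triisopropylsilyloxy)phenoxy]-2-[2,2-dimethyl-8-(triisopropylsilyloxy)-2H-chromen-6-yl]acrylate | CC(C)[Si](Oc1cc(O[Si](C(C)C)(C(C)C)C(C)C)cc(O/C=C(\C(=O)OC(C)(C)C)c2cc(O[Si](C(C)C)(C(C)C)C(C)C)c3OC(C)(C)C=Cc3c2)c1)(C(C)C)C(C)C
F3 | step 9 | trimethylsilyl (Z)-3-[3,5-bis(triisopropylsilyloxy)phenoxy]-2-[2,2-dimethyl-8-(triisopropylsilyloxy)-2H-chromen-6-yl]acrylate | CC(C)[Si](Oc1cc(O[Si](C(C)C)(C(C)C)C(C)C)cc(O/C=C(\C(=O)O[Si](C)(C)C)c2cc(O[Si](C(C)C)(C(C)C)C(C)C)c3OC(C)(C)C=Cc3c2)c1)(C(C)C)C(C)C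
F4 | step 9 | (Z)-3-[3,5-bis(triisopropylsilyloxy)phenoxy]-2-[2,2-dimethyl-8-(triisopropylsilyloxy)-2H-chromen-6-yl]acrylic acid | CC(C)[Si](Oc1cc(O[Si](C(C)C)(C(C)C)C(C)C)cc(O/C=C(\C(=O)O)c2cc(O[Si](C(C)C)(C(C)C)C(C)C)c3OC(C)(C)C=Cc3c2)c1)(C(C)C)C(C)C
F5 | step 9 | (Z)-3-[3,5-bis(triisopropylsilyloxy)phenoxy]-2-[2,2-dimethyl-8-(triisopropylsilyloxy)-2H-chromen-6-yl]acrylic trifluoroacetic anhydride | CC(C)[Si](Oc1cc(O[Si](C(C)C)(C(C)C)C(C)C)cc(O/C=C(\C(=O)OC(=O)C(F)(F)F)c2cc(O[Si](C(C)C)(C(C)C)C(C)C)c3OC(C)(C)C=Cc3c2)c1)(C(C)C)C(C)C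
F6 | step 9 | 3-[2,2-dimethyl-8-(triisopropylsilyloxy)-2H-chromen-6-yl]-5,7-bis(triisopropylsilyloxy)-4H-chromen-4-one | CC(C)[Si](Oc1cc(O[Si](C(C)C)(C(C)C)C(C)C)c2c(c1)occ(-c1cc(O[Si](C(C)C)(C(C)C)C(C)C)c3OC(C)(C)C=Cc3c1)c2=O)(C(C)C)C(C)C
F7 | step 9 | 5,7-dihydroxy-3-(8-hydroxy-2,2-dimethyl-2H-chromen-6-yl)-4H-chromen-4-one | Oc1cc(O)c2c(c1)occ(-c1cc(O)c3OC(C)(C)C=Cc3c1)c2=O
F8 | step 9 | 3-[2,2-dimethyl-8-(triisopropylsilyloxy)-2H-chromen-6-yl]-5-hydroxy-7-(triisopropylsilyloxy)-4H-chromen-4-one | CC(C)[Si](Oc1cc(O)c2c(c1)occ(-c1cc(O[Si](C(C)C)(C(C)C)C(C)C)c3OC(C)(C)C=Cc3c1)c2=O)(C(C)C)C(C)C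
F9 | step 7 | tert-butyl (Z)-2-[2,2-dimethyl-8-(triisopropylsilyloxy)-2H-chromen-6-yl]-3-(trifluoromethylsulfonyloxy)acrylate | FC(F)(F)S(=O)(=O)O/C=C(\C(=O)OC(C)(C)C)c1cc(O[Si](C(C)C)(C(C)C)C(C)C)c2OC(C)(C)C=Cc2c1
F10 | step 4 | 2,2-dimethyl-8-(triisopropylsilyloxy)-2H-chromene-6-carboxylic acid | OC(=O)c1cc(O[Si](C(C)C)(C(C)C)C(C)C)c2OC(C)(C)C=Cc2c1
F11 | step 4 | 2,2-dimethyl-8-(triisopropylsilyloxy)-2H-chromene-6-carbonyl chloride | ClC(=O)c1cc(O[Si](C(C)C)(C(C)C)C(C)C)c2OC(C)(C)C=Cc2c1
F12 | step 4 | 2-diazo-1-[2,2-dimethyl-8-(triisopropylsilyloxy)-2H-chromen-6-yl]ethan-1-one | [N-]=[N+]=CC(=O)c1cc(O[Si](C(C)C)(C(C)C)C(C)C)c2OC(C)(C)C=Cc2c1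
F13 | step 4 | tert-butyl 2-[2,2-dimethyl-8-(triisopropylsilyloxy)-2H-chromen-6-yl]acetate | CC(C)(C)OC(=O)Cc1cc(O[Si](C(C)C)(C(C)C)C(C)C)c2OC(C)(C)C=Cc2c1
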